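**Assumptions.** The SMILES is taken as authoritative: (1R,5R,10R,14S), with a trans-fused α-methylene lactone at C1/C14, a butenolide at C8–C10, and "5β" = 5R. Cembrane numbering is used throughout. The route has not been run; stereochemical outcomes at steps 13 and 14 are predictions from standard models.

## Retrosynthetic overview

1. Target ⇐ ovatodiolide (19) by a late Schenck ene reaction (¹O₂) at the C4=C5 olefin, setting C5.
2. Ovatodiolide ⇐ butenolide aldehyde 18 by intramolecular allylboration/lactonisation, forming C1–C14, the 14-membered ring and the trans α-methylene lactone together.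
3. Butenolide (C8=C9) ⇐ RCM of the ester of allylic alcohol 6 with acrylic acid 16.
4. Acid 16 ⇐ sp³–sp² Negishi coupling (C7–C8) of a (Z)-2-(methoxycarbonyl)allylboronate bromide (13); 13 comes from homoprenyl bromide, 2-butynoic acid and ICH₂Bpin. Alcohol 6 (C10) ⇐ catalytic asymmetric vinylogous Mukaiyama aldol.
5. Ring order: butenolide → macrocycle plus α-methylene-γ-lactone → C5 hydroperoxide.

## Route

**Step 1**
Reactants: 1, methyl 3-methylbut-2-enoate
Product: 2, tert-butyl[(1-methoxy-3-methylbuta-1,3-dien-1-yl)oxy]dimethylsilane (silyl dienol ether)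
Conditions: LDA, THF, −78 °C; TBSCl, DMPU, −78 °C → rt
Reagents that add atoms: TBSCl, CC(C)(C)[Si](C)(C)Cl
Why: Kinetic γ-deprotonation of the senecioate and O-silylation gives the dienolate equivalent (silyl ketene acetal formation); no stereocentre.

**Step 2**
Reactants: 2; 3, (E)-cinnamaldehyde
Product: 4, methyl (2E,5R,6E)-5-hydroxy-3-methyl-7-phenylhepta-2,6-dienoate
Conditions: SiCl₄, bisphosphoramide catalyst (2 mol %, the enantiomer that furnishes (5R)-4), i-Pr₂NEt (cat.), CH₂Cl₂, −78 °C; aq. KF/NaHCO₃
Reagents that add atoms: none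
Why: Lewis-base-activated SiCl₄ vinylogous Mukaiyama aldol, γ-selective and (E)-selective; catalyst-controlled Re-face attack sets C10 as R (one calibration run settles which catalyst enantiomer to use), and the styryl group is the later RCM handle.

**Step 3**
Reactants: 4
Product: 5, (2E,5R,6E)-3-methyl-7-phenylhepta-2,6-diene-1,5-diol
Conditions: DIBAL-H (3.5 equiv), CH₂Cl₂, −78 → 0 °C; Rochelle salt
Reagents that add atoms: none
Why: 1,2-Reduction of the enoate to the allylic alcohol; C10 and both olefins are untouched.

**Step 4**
Reactants: 5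
Product: 6, (2E,5R,6E)-5-hydroxy-3-methyl-7-phenylhepta-2,6-dienal
Conditions: TEMPO (10 mol %), PhI(OAc)₂, CH₂Cl₂, rt
Reagents that add atoms: none
Why: Oxoammonium oxidation is selective for the primary allylic alcohol over the secondary carbinol, giving the C14 enal under neutral conditions.

**Step 5**
Reactants: 7, 5-bromo-2-methylpent-2-ene (homoprenyl bromide)
Product: 8, (E)-5-bromo-2-methylpent-2-en-1-ol
Conditions: SeO₂ (0.3 equiv), t-BuOOH, CH₂Cl₂, rt; then NaBH₄, MeOH, 0 °C
Reagents that add atoms: SeO₂/t-BuOOH as O source, O=[Se]=O and CC(C)(C)OO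
Why: Riley allylic oxidation (ene/[2,3]) functionalises only the (E)-methyl, fixing the 4E trisubstituted olefin; borohydride returns any over-oxidised enal.

**Step 6**
Reactants: 8
Product: 9, (E)-1,5-dibromo-2-methylpent-2-ene
Conditions: PBr₃ (0.4 equiv), Et₂O, 0 °C
Reagents that add atoms: PBr₃, BrP(Br)Br
Why: SN2 bromination of the primary allylic alcohol with retention of olefin geometry.

**Step 7**
Reactants: 9; 10, 2-butynoic acid
Product: 11, methyl (E)-9-bromo-6-methylnon-6-en-2-ynoate
Conditions: 10 (1.1 equiv), LDA (2.2 equiv), THF–HMPA, −78 °C; add 9, −78 → −30 °C; then MeI, rt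
Reagents that add atoms: MeI, CI
Why: The 2-butynoate dianion alkylates at its γ-carbon, and the allylic bromide reacts far faster than the homoallylic primary bromide; the carboxylate is then O-methylated in the same pot.

**Step 8**
Reactants: 11; 12, 2-(iodomethyl)-4,4,5,5-tetramethyl-1,3,2-dioxaborolane (ICH₂Bpin)
Product: 13, methyl (2Z,6E)-9-bromo-6-methyl-2-[(pinacolatoboryl)methyl]nona-2,6-dienoate
Conditions: DIBAL-H (1.2 equiv), HMPA, THF, 0 °C; then 12, 0 °C → rt
Reagents that add atoms: 12 (numbered reactant)
Why: Conjugate hydroalumination of the alkynoate followed by C-alkylation of the α-aluminio acrylate/allenolate with the α-halo boronate puts CH₂Bpin cis to the new β-H, so the chain ends up cis to CO₂Me (Z).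

**Step 9**
Reactants: 13; 14, tert-butyl 2-bromoacrylate
Product: 15, 1-tert-butyl 11-methyl (5E,9Z)-6-methyl-2-methylidene-10-[(pinacolatoboryl)methyl]undeca-5,9-dienedioate
Conditions: Zn dust (TMSCl/BrCH₂CH₂Br activated), LiCl, THF, 50 °C; then 14, Pd(OAc)₂/SPhos (2/4 mol %), THF, rt
Reagents that add atoms: 14 (numbered reactant)
Why: LiCl-promoted zinc insertion into the primary bromide and base-free Negishi sp³–sp² coupling form C7–C8; without base the allyl-Bpin does not transmetalate, and both esters are tolerated.

**Step 10**
Reactants: 15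
Product: 16, (5E,9Z)-11-methoxy-6-methyl-2-methylidene-11-oxo-10-[(pinacolatoboryl)methyl]undeca-5,9-dienoic acid
Conditions: TFA/CH₂Cl₂ (1:4), 0 °C → rt (alternative: TMSOTf, 2,6-lutidine)
Reagents that add atoms: none
Why: Acidolysis of the tert-butyl ester leaves the methyl ester intact, and the electron-poor 2-carboalkoxy allylboronate is expected to tolerate brief acid exposure.

**Step 11**
Reactants: 16; 6
Product: 17, the (1E,3R,5E)-5-methyl-7-oxo-1-phenylhepta-1,5-dien-3-yl ester of acid 16
Conditions: DIC, DMAP (cat.), CH₂Cl₂, 0 °C → rt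
Reagents that add atoms: none
Why: Steglich esterification of the only hydroxyl present; the boronate adds to aldehydes only on heating, so the enal survives, and C10 is not touched.

**Step 12**
Reactants: 17
Product: 18, methyl (2Z,6E)-6-methyl-9-{(5R)-5-[(2E)-2-methyl-4-oxobut-2-en-1-yl]-2-oxo-2,5-dihydrofuran-3-yl}-2-[(pinacolatoboryl)methyl]nona-2,6-dienoate
Conditions: Grubbs II (10 mol %), CH₂Cl₂ (5 mM), 40 °C (styrene lost)
Reagents that add atoms: none
Why: Ring-closing metathesis between the 1,1-disubstituted acrylate and the styrenyl olefin gives the α,γ-disubstituted butenolide; the trisubstituted olefins, the enal and the boronate are not metathesis substrates.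

**Step 13**
Reactants: 18
Product: 19, ovatodiolide (1R,10R,14S; 4E,12E)
Conditions: PhMe (1 mM), 110 °C, 48 h; then p-TsOH (cat.), rt (MeOBpin lost)
Reagents that add atoms: none
Why: Intramolecular thermal allylboration through a closed chair (Zimmerman–Traxler) transition state, then lactonisation. Because C2 is trans to CH₂Bpin, it and the aldehyde's alkenyl group both sit equatorial, giving the anti adduct and hence the trans lactone. The choice between the two anti products, (1R,14S) and (1S,14R), rests on macrocyclic control from C10; I expect the natural isomer to be major but cannot prove it, and the minor isomer would be removed by chromatography.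

**Step 14**
Reactants: 19
Product: 20, 4-methylene-5β-hydroperoxyovatodiolide (1R,5R,10R,14S)
Conditions: O₂, TPP (cat.), hν (visible), CH₂Cl₂, 0 °C; chromatographic separation
Reagents that add atoms: singlet oxygen, O=O
Why: Schenck ene reaction; the cis effect directs H-abstraction to the disubstituted side (C18 methyl), placing OOH on C5 and the double bond exocyclic, with attack from the exposed face predicted to give 5R. The C12=C13 olefin is deactivated by the allylic lactone oxygen and the conjugated olefins are inert. The 4-hydroperoxy-5-ene regioisomer and the 5-epimer are expected by-products.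

## Compound list

1 | methyl 3-methylbut-2-enoate | COC(=O)C=C(C)C | starting material
2 | TBS dienol ether of 1 | COC(O[Si](C)(C)C(C)(C)C)=CC(C)=C | intermediate
3 | (E)-cinnamaldehyde | O=C/C=C/c1ccccc1 | starting material
4 | methyl (2E,5R,6E)-5-hydroxy-3-methyl-7-phenylhepta-2,6-dienoate | COC(=O)/C=C(\C)C[C@@H](O)/C=C/c1ccccc1 | intermediate
5 | (2E,5R,6E)-3-methyl-7-phenylhepta-2,6-diene-1,5-diol | OC/C=C(\C)C[C@@H](O)/C=C/c1ccccc1 | intermediate
6 | (2E,5R,6E)-5-hydroxy-3-methyl-7-phenylhepta-2,6-dienal | O=C/C=C(\C)C[C@@H](O)/C=C/c1ccccc1 | intermediate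
7 | 5-bromo-2-methylpent-2-ene | CC(C)=CCCBr | starting material
8 | (E)-5-bromo-2-methylpent-2-en-1-ol | OC/C(C)=C/CCBr | intermediate
9 | (E)-1,5-dibromo-2-methylpent-2-ene | BrC/C(C)=C/CCBr | intermediate
10 | 2-butynoic acid | CC#CC(=O)O | starting material
11 | methyl (E)-9-bromo-6-methylnon-6-en-2-ynoate | COC(=O)C#CCC/C(C)=C/CCBr | intermediate
12 | 2-(iodomethyl)-4,4,5,5-tetramethyl-1,3,2-dioxaborolane | ICB1OC(C)(C)C(C)(C)O1 | starting material
13 | methyl (2Z,6E)-9-bromo-6-methyl-2-[(Bpin)methyl]nona-2,6-dienoate | COC(=O)/C(CB1OC(C)(C)C(C)(C)O1)=C\CC/C(C)=C/CCBr | intermediate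
14 | tert-butyl 2-bromoacrylate | C=C(Br)C(=O)OC(C)(C)C | starting material
15 | 1-tert-butyl 11-methyl (5E,9Z)-6-methyl-2-methylidene-10-[(Bpin)methyl]undeca-5,9-dienedioate | C=C(CC/C=C(\C)CC/C=C(/CB1OC(C)(C)C(C)(C)O1)C(=O)OC)C(=O)OC(C)(C)C | intermediate
16 | corresponding C19 carboxylic acid | C=C(CC/C=C(\C)CC/C=C(/CB1OC(C)(C)C(C)(C)O1)C(=O)OC)C(=O)O | intermediate
17 | ester of 16 with alcohol 6 (RCM precursor) | O=C/C=C(\C)C[C@@H](OC(=O)C(=C)CC/C=C(\C)CC/C=C(/CB1OC(C)(C)C(C)(C)O1)C(=O)OC)/C=C/c1ccccc1 | intermediate
18 | (5R)-butenolide enal bearing the (Z)-allylboronate | O=C/C=C(\C)C[C@@H]1C=C(CC/C=C(\C)CC/C=C(/CB2OC(C)(C)C(C)(C)O2)C(=O)OC)C(=O)O1 | intermediate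
19 | ovatodiolide (1R,10R,14S) | C=C1C(=O)O[C@H]2/C=C(\C)C[C@@H]3C=C(CC/C=C(\C)CC[C@H]12)C(=O)O3 | intermediate
20 | 4-methylene-5β-hydroperoxyovatodiolide (1R,5R,10R,14S) | C=C1C(=O)O[C@H]2/C=C(\C)C[C@@H]3C=C(CC[C@@H](OO)C(=C)CC[C@H]12)C(=O)O3 | target

## Summary

**Total steps:** 14.
**Longest linear sequence:** 10 (steps 5–14, from 7). The western branch is 8 (steps 1–4, then 11–14).

**Three steps most likely to fail, with fallbacks:**

1. **Step 13 (macrocyclic allylboration/lactonisation).** The facial selectivity relative to C10 and the efficiency of 14-membered ring closure are both uncertain. Fallback: set C1/C14 intermolecularly under reagent control (a TBS-protected form of 6 plus boronate 15 with a chiral phosphoric acid or a chiral-diol boronate), then close the ring by Yamaguchi macrolactonisation of C10–OH onto the C19 acid and form the butenolide by transannular RCM.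

2. **Step 14 (Schenck ene).** Regioselectivity (5-OOH/exo-methylene versus 4-OOH/Δ5) and C5 facial selectivity may be poor. Fallback: a stepwise oxygenation. Epoxidise C4=C5 of 19 (the most nucleophilic olefin), isomerise the epoxide to the 4-methylene-5-ol with an aluminium amide, adjust the C5 configuration if needed (oxidation then CBS reduction), and convert the alcohol to the hydroperoxide by sulfonate displacement with H₂O₂ with inversion.

3. **Step 9 (zinc insertion/Negishi in the presence of the allyl-Bpin).** Insertion may be sluggish or the bromoacrylate may polymerise. Fallback: form C7–C8 by enolate chemistry instead of cross-coupling. Alkylate tert-butyl diethylphosphonoacetate with bromide 13, then unveil the α-methylene by Horner–Wadsworth–Emmons reaction with formaldehyde at 0 °C, and continue from 15.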